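(The readings are simulated from invented constants; scatter was added.)

Read the runs below for one thing: how much of the catalyst charge the impurity can take away from the rate.

| flask | substrate | coupling partner | free catalyst | impurity | remark |
|---|---|---|---|---|---|
| autumn | 0.20 M | 0.40 M | 0.20 mM | 38 µM | the very flask that is asked about, followed so far |
| dawn | 0.20 M | 0.20 M | 0.20 mM | 38 µM | run made earlier |
| flask | 0.20 M | 0.400 M | 0.20 mM | 38 µM |  |

| run | time / h | product / % | substrate / % |
|---|---|---|---|
| autumn | 0.333 | 0.2 | 99.0 |
| autumn | 0.500 | 1.9 | 97.5 |
| autumn | 0.833 | 2.7 | 98.5 |
| autumn | 1.33 | 4.1 | 97.2 |
| autumn | 2.50 | 6.4 | 95.3 |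
| autumn | 4.00 | 8.5 | 91.6 |
| dawn | 0.200 | 0.1 | 98.6 |
| dawn | 0.667 | 2.3 | 98.2 |
| dawn | 1.00 | 3.2 | 97.8 |
| dawn | 2.00 | 4.2 | 96.0 |
| dawn | 2.50 | 5.3 | 94.4 |
| dawn | 3.00 | 6.9 | 93.3 |

(readings scatter by 0.5 percentage points)

- the analysis behind the earlier runs scatters by 0.5 percentage points, standard deviation
- no earlier run changes the charge of free catalyst; that part of a forecast is a guess

* apparent order in free catalyst when 5.0% of the substrate are converted (percent change of the rate of making product for one percent more free catalyst charged)
* factor on the rate of making product when 5.0% of the substrate are converted if free catalyst is charged twice over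

Divide the impurity charged by the free catalyst charged, and carry the poison share 0.190, the impurity charged over the free catalyst charged, as the fraction of the charge lost to catalyst poisoning if each impurity removes one catalyst for good. Freeze the rest: suppose the rate follows the surviving catalyst, and that the impurity charge stays as it is when the catalyst charge changes. For the ceiling, let the flask lose the whole share before 5.0% conversion, so that the order is one over one minus the share, 1.23, and a doubled charge multiplies the rate by 2.23. For the floor, let the impurity take nothing, which gives order 1 and factor 2.

Tighten this with the autumn run, whose product rose by 0.0324 /h of the substrate charged up to 0.833 h and by 0.0165 /h from 1.33 h to 4.00 h. That is a fall of 0.492 as read, with its scatter, and it is more than the poison share, so the readings do not hold the loss below the ceiling, and I commit to the ceiling. The forecast, which reasoned that the impurity “could bind catalyst tightly”, gave 1.15 and 2.2, both below my ceiling and above the floor.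

The flask gives order 1.2 and factor 2.23.

    substrate + free catalyst → catalyst intermediate A (k = 590 /M/h)
    coupling partner + catalyst intermediate A → catalyst intermediate B (k = 830 /M/h)
    catalyst intermediate B → free catalyst + product (k = 41.0 /h)
    free catalyst + impurity → spent catalyst (k = 51000 /M/h)

In the flask at 4.00 h, spent catalyst holds 19.0% of the catalyst charged, and the impurity is down to 0.0242% of its own charge. Put the poison share to use at 80.0 h: it leaves 81.0% of the catalyst charged working, and the flask then holds 81.0% of the catalyst charged as free catalyst, catalyst intermediate A and catalyst intermediate B together, of which free catalyst is 77.4%.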